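## Structural features

Ferutinine is a daucane ester: a cyclopentane (C1–C5) and a cycloheptene (C1, C5–C10) share the C1–C5 bond of a bicyclo[5.3.0]decene. The atom labels used throughout are: C1 quaternary ring-fusion carbon with CH3; C2, C3 CH2; C4 C(OH)(isopropyl); C5 ring-fusion CH; C6 CH–O–acyl; C7 CH2; C8 =C(CH3); C9 =CH; C10 CH2. "β" is the face of the C1 methyl group and "α" the opposite face.

The ring fusion is trans (CH3 on C1 β, H on C5 α). Four contiguous stereocentres radiate from C5: C1 (R), C5 (S), C4 (R, tertiary OH β, isopropyl α) and C6 (S, ester oxygen α). The only alkene, C8=C9, is trisubstituted and lies β,γ to C6 and one CH2 away from the quaternary carbon. Fragile points are the base-labile phenolic benzoate, the tertiary alcohol 1,3 to the ester oxygen, and, in any precursor with a carbonyl at C4 or C6, the epimerisable C5–H and the retro-aldol/dehydration-prone β-oxygen.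

The real difficulty is the seven-membered ring carrying an all-carbon quaternary centre at the ring fusion, plus the relay of configuration from that centre to C5, C6 and C4 with a trans fusion.

The key step exploits the pattern C5(sp2)=C6–C7H2–C8=C9 with a C10–C1 σ bond. If C5=C6 is written as a second alkene, the seven-membered ring is a cyclohepta-1,4-diene with C7 between the two alkenes and C1–C10 as the bond a Cope rearrangement forms. That is the product pattern of a cis-divinylcyclopropane (ring C6–C7–C8) rearrangement.

## Logic of the disconnections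

**21 ⇒ 20 ⇒ 18 + 19.** The C6–O–C(=O)Ar ester bond is cut, with the phenol masked as its acetate. It is the only heteroatom link between the terpenoid and the aromatic part, and 18 offers one secondary and one tertiary hydroxyl, so the acylation is site-selective without protection. Gain: the base-sensitive aryl ester is absent from every C–C bond-forming and hydride step. Demand: acylate a hindered secondary alcohol, then free the phenol without cleaving the benzoate.

**18 ⇒ 17.** The C4–CH(CH3)2 bond is cut; the tertiary carbinol is the retron of a carbonyl addition. Gain: one stereocentre and three carbons removed, leaving a cyclopentanone whose β face carries both the C5–C6 bond and the C1 methyl group. Demand: α-face addition of a branched nucleophile to an enolisable ketone without touching C5.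

**17 ⇒ 16 ⇒ 14 ⇒ 13 ⇒ 12.** No skeletal bond is cut. The C4 ketone is carried as a dioxolane, the C6 hydroxyl as a silyl ether, and the C8 methyl group is traced back to a methyl ester (C–O bonds only). The ester is kept because the key step needs an acceptor on C8 and because it deactivates C8=C9 while C5=C6 is functionalised. Demand: remove the allylic oxygen without shifting the alkene.

**12 ⇒ 10.** The C5–H and C6–O bonds are cut together, as one syn addition to the C5=C6 alkene. Gain: two stereocentres removed, leaving a diene whose only stereocentre is C1. Demand: attack on the α face and discrimination between C5=C6 and the enoate alkene.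

**10 ⇒ 4 + 8 (through 9).** The key disconnection cuts C1–C10 and C7–C8 of the seven-membered ring. Forward, C7–C8 and C6–C8 form in a cyclopropanation and C6–C8 is then exchanged for C1–C10 in a Cope rearrangement. Gain: a bicyclic diene with a quaternary stereocentre collapses to an achiral monocyclic diene and a five-carbon diazo ester, and every later stereocentre is derived from C1. Demand: site-selective, cis-selective and enantioselective cyclopropanation of the vinyl group, then a rearrangement in which the reacting alkene terminus carries a Z methyl group.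

**4 ⇒ 3 ⇒ 2 ⇒ 1.** The ring–vinyl bond (C5–C6) is cut as a cross-coupling. The ketal is installed before coupling so that the diene is never exposed to acid, and the alkenyl bromide comes from α-bromination of the enone. Demand: coupling at a bromide flanked by a spiro ketal and a methyl group.

**8 ⇒ 7 ⇒ 6 ⇒ 5.** The vinyl group of the diazo ester is traced to a β-hydroxy and then a β-keto ester (C–O cut), and the diazo group to diazo transfer on the active methylene. Demand: 8 must be made cold and used at once.

## Other disconnections considered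

**Alternative 1:** (first to come to mind) cut C8=C9 by ring-closing metathesis. Forward: the cyclopentane diene-diol A1, carrying all four stereocentres, is closed with the second-generation Grubbs catalyst to 18. The ring closure creates no stereocentre, so the whole stereochemical problem must be solved on an open cyclopentane. The quaternary centre would need an asymmetric conjugate allylation of a β-methylcyclopentenone, a poorly served substrate class. C5 and C6 would then depend on methyl-versus-allyl discrimination in an aldol step. The chosen plan sets C1 catalytically while building the ring and derives the rest from it.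

**Alternative 2:** cut C1–C5 and C9–C10 in a rhodium-catalysed intramolecular (5+2) cycloaddition of the vinylcyclopropane–alkene A2 to the hydroazulene A3. The metallacycle mechanism places the new alkene next to the ring fusion (C6=C7, not C8=C9) and generally favours a cis 5–7 fusion. The methyl-bearing cyclopropane also raises a regiochemical question of which ring bond opens. A3 would therefore need alkene transposition, oxygenation at C6 and correction of the ring fusion at a quaternary centre that cannot be epimerised. The (4+3) route delivers the alkene and the C6 handle in their final positions.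

**Alternative 3:** single-carbon ring expansion: insert C9 into the six-membered ketone of the trans-hydrindanone A4 (diazoalkane or siloxycyclopropane homologation) to the cycloheptanone A5. The two α-carbons of the ketone (C7 and C10) are both CH2, so the migrating bond is not differentiated. The methyl group and the alkene would still have to be introduced regioselectively from a ketone with two similar enolisation sites. The ring expansion also creates no stereocentre, so A4 must already hold all four. This is less step-economical than forming ring and quaternary centre together.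

Key step: step 7

Assumption: the sense of induction of the prolinate catalyst is taken from its behaviour with monosubstituted alkenes, which points to the (S)-ligand series for (1S,2S)-9; if the opposite sense is found, the mirror-image catalyst Rh2(R-DOSP)4 is used with no other change.

Remark: 2 and 19 are also purchasable; 2 is made here from 1 because the enone 1 is the cheaper entry.

## Route

Step 1
Reactants: 1 3-methylcyclopent-2-en-1-one
Product: 2 2-bromo-3-methylcyclopent-2-en-1-one
Conditions: Br2, CH2Cl2, 0 °C; then Et3N, 0 °C to rt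
Reagents that add atoms: bromine, BrBr
Why: α-Bromination of an enone by addition–elimination: bromine adds across the alkene and triethylamine removes HBr from the only acidic position, α to the carbonyl; no stereocentre is formed.

Step 2
Reactants: 2 2-bromo-3-methylcyclopent-2-en-1-one
Product: 3 6-bromo-7-methyl-1,4-dioxaspiro[4.4]non-6-ene
Conditions: HOCH2CH2OH, p-TsOH·H2O (cat.), benzene, reflux, Dean–Stark
Reagents that add atoms: ethylene glycol, OCCO
Why: Acid-catalysed ketalisation with azeotropic removal of water; the vinylic bromine holds the double bond in place, as is usual for 2-bromocycloalkenone ketals, and removing the carbonyl makes the later diene electron-rich.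

Step 3
Reactants: 3 6-bromo-7-methyl-1,4-dioxaspiro[4.4]non-6-ene
Product: 4 6-ethenyl-7-methyl-1,4-dioxaspiro[4.4]non-6-ene
Conditions: vinylB(pin), Pd(dppf)Cl2 (5 mol %), Cs2CO3, 1,4-dioxane/H2O, 80 °C
Reagents that add atoms: vinylboronic acid pinacol ester, C=CB1OC(C)(C)C(C)(C)O1
Why: Suzuki–Miyaura coupling of an alkenyl bromide with a small vinylboronate; the basic medium leaves the acid-labile allylic ketal untouched.

Step 4
Reactants: 5 methyl acetoacetate
Product: 6 methyl 2-diazo-3-oxobutanoate
Conditions: p-ABSA, Et3N, MeCN, 0 °C to rt
Reagents that add atoms: 4-acetamidobenzenesulfonyl azide, CC(=O)Nc1ccc(cc1)S(=O)(=O)N=[N+]=[N-]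
Why: Regitz diazo transfer to an active methylene compound.

Step 5
Reactants: 6 methyl 2-diazo-3-oxobutanoate
Product: 7 methyl 2-diazo-3-hydroxybutanoate (racemic)
Conditions: NaBH4, MeOH, 0 °C
Reagents that add atoms: none
Why: Borohydride reduces the ketone and leaves the ester and the acceptor-stabilised diazo group; the carbinol centre is racemic and is destroyed in the next step.

Step 6
Reactants: 7 methyl 2-diazo-3-hydroxybutanoate
Product: 8 methyl 2-diazobut-3-enoate
Conditions: POCl3, Et3N, CH2Cl2, 0 °C; used at once
Reagents that add atoms: none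
Why: Dehydration through the dichlorophosphate (E2 with triethylamine) gives the vinyldiazoacetate, which is used cold and immediately because it slowly closes to a 3H-pyrazole.

Step 7
Reactants: 4 6-ethenyl-7-methyl-1,4-dioxaspiro[4.4]non-6-ene; 8 methyl 2-diazobut-3-enoate
Product: 10 methyl (8aR)-3,3-(ethylenedioxy)-8a-methyl-1,2,3,5,8,8a-hexahydroazulene-6-carboxylate, via cis-divinylcyclopropane 9 (not isolated)
Conditions: Rh2(S-DOSP)4 (1 mol %), hexanes, −40 °C to rt, slow addition of 8; then toluene, 80–100 °C
Reagents that add atoms: none
Why: The divalent-rhodium prolinate decomposes 8 to a donor/acceptor vinylcarbenoid, which adds to the monosubstituted vinyl group of 4 (the tetrasubstituted ring alkene is inert) to give the cis-divinylcyclopropane 9, and 9 then undergoes a Cope ([3,3]) rearrangement that breaks C6–C8 and forms C1–C10. The closest known reaction type is the tandem asymmetric cyclopropanation/divinylcyclopropane rearrangement of vinyldiazoacetates with 1,3-dienes (a formal (4+3) cycloaddition), which is known for cyclic and acyclic dienes and for dienes whose reacting terminus is fully substituted, so that a quaternary carbon is formed. The three-membered ring is closed by concerted carbenoid addition and the seven-membered ring by a concerted suprafacial sigmatropic shift through a boat-shaped six-atom array, driven by release of cyclopropane strain (about 27 kcal/mol). The one stereocentre that survives, C1, is set by chirality transfer: the chiral carboxylate ligands choose the face of the vinyl group (hence (1S,2S)-9), and the boat geometry, with both alkenes over the three-membered ring, lets C10 reach only one face of the ring alkene, giving (R) at C1. The step needs site selectivity (secured by the steric difference between the two alkenes of 4), cis diastereoselectivity (inherent to donor/acceptor carbenoids, which place the donor vinyl group cis to the alkene substituent) and enantiofacial selectivity (catalyst control). The C1 methyl group is the Z substituent of the reacting terminus and points at the cyclopropane CH2 in the boat, so the rearrangement is expected to need the heating period.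

Step 8
Reactants: 10 methyl (8aR)-3,3-(ethylenedioxy)-8a-methyl-1,2,3,5,8,8a-hexahydroazulene-6-carboxylate
Product: 12 methyl (3aS,4S,8aR)-3,3-(ethylenedioxy)-4-hydroxy-8a-methyl-1,2,3,3a,4,5,8,8a-octahydroazulene-6-carboxylate, via C6-alkylborane 11 (not isolated)
Conditions: BH3·THF, THF, 0 °C to rt; then NaOH (aq), H2O2, 0 °C
Reagents that add atoms: hydrogen peroxide, OO (oxygen at C6); borane–tetrahydrofuran, [BH3-][O+]1CCCC1 (boron of 11 only)
Why: Hydroboration–oxidation: borane adds syn across the electron-rich trisubstituted C5=C6 bond (the enoate C8=C9 is deactivated), with boron at the less substituted C6 and hydrogen at C5. Addition from the face opposite the angular methyl group, as with 5-ene steroids and 7a-methylhydrindenes, should place H5 and the C6 oxygen both α (trans fusion, 4S); the oxidation proceeds with retention.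

Step 9
Reactants: 12 methyl (3aS,4S,8aR)-3,3-(ethylenedioxy)-4-hydroxy-8a-methyl-1,2,3,3a,4,5,8,8a-octahydroazulene-6-carboxylate
Product: 13 methyl (3aS,4S,8aR)-3,3-(ethylenedioxy)-8a-methyl-4-(triethylsilyloxy)-1,2,3,3a,4,5,8,8a-octahydroazulene-6-carboxylate
Conditions: Et3SiCl, imidazole, DMAP (cat.), DMF, rt
Reagents that add atoms: chlorotriethylsilane, CC[Si](Cl)(CC)CC
Why: Silylation of the secondary alcohol under basic conditions that do not touch the ketal; it keeps the hydroxyl out of the sulfation and hydride steps.

Step 10
Reactants: 13 methyl (3aS,4S,8aR)-3,3-(ethylenedioxy)-8a-methyl-4-(triethylsilyloxy)-1,2,3,3a,4,5,8,8a-octahydroazulene-6-carboxylate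
Product: 14 [(3aS,4S,8aR)-3,3-(ethylenedioxy)-8a-methyl-4-(triethylsilyloxy)-1,2,3,3a,4,5,8,8a-octahydroazulen-6-yl]methanol
Conditions: i-Bu2AlH, CH2Cl2, −78 °C; Rochelle salt work-up
Reagents that add atoms: none
Why: 1,2-Reduction of the conjugated ester by diisobutylaluminium hydride at low temperature gives the allylic alcohol; ketal and silyl ether are inert.

Step 11
Reactants: 14 [(3aS,4S,8aR)-3,3-(ethylenedioxy)-8a-methyl-4-(triethylsilyloxy)-1,2,3,3a,4,5,8,8a-octahydroazulen-6-yl]methanol
Product: 16 (3aS,4S,8aR)-3,3-(ethylenedioxy)-6,8a-dimethyl-4-(triethylsilyloxy)-1,2,3,3a,4,5,8,8a-octahydroazulene, via pyridinium allylic sulfate 15 (not isolated)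
Conditions: SO3·pyridine, THF, 0 °C to rt; then LiAlH4, 0 °C to rt
Reagents that add atoms: sulfur trioxide–pyridine, [O-]S(=O)(=O)[n+]1ccccc1 (sulfate of 15 only; 16 gains hydrogen only)
Why: Deoxygenation of a primary allylic alcohol through its sulfate monoester: hydride displaces sulfate at the primary carbon (SN2), which keeps the double bond at C8=C9; no stereocentre is touched.

Step 12
Reactants: 16 (3aS,4S,8aR)-3,3-(ethylenedioxy)-6,8a-dimethyl-4-(triethylsilyloxy)-1,2,3,3a,4,5,8,8a-octahydroazulene
Product: 17 (3aR,8S,8aS)-8-hydroxy-3a,6-dimethyl-3,3a,4,7,8,8a-hexahydroazulen-1(2H)-one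
Conditions: HCl (1 M aq), THF, 0 °C to rt
Reagents that add atoms: water, O
Why: Aqueous acid hydrolyses the dioxolane and the triethylsilyl ether in one operation; the conditions are kept mild because C5 is now α to a ketone and β-hydroxy ketones can dehydrate.

Step 13
Reactants: 17 (3aR,8S,8aS)-8-hydroxy-3a,6-dimethyl-3,3a,4,7,8,8a-hexahydroazulen-1(2H)-one
Product: 18 jaeschkeanadiol, (3R,3aS,4S,8aR)-6,8a-dimethyl-3-(propan-2-yl)-1,2,3,3a,4,5,8,8a-octahydroazulene-3,4-diol
Conditions: i-PrMgCl, CeCl3 (anhydrous), THF, −78 °C; NH4Cl (aq)
Reagents that add atoms: isopropylmagnesium chloride, CC(C)[Mg]Cl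
Why: Addition of an organocerium reagent (from the Grignard reagent and CeCl3) to a hindered, enolisable ketone; the low basicity of the cerium reagent suppresses enolisation and β-hydride reduction. Relative to the cyclopentanone the C5–C6 bond and the angular methyl group are both on the β face, so the isopropyl group should enter from the α face, possibly delivered by the cerium alkoxide of the α-oriented C6 oxygen, giving the β tertiary alcohol (3R).

Step 14
Reactants: 18 jaeschkeanadiol; 19 4-acetoxybenzoyl chloride
Product: 20 (3R,3aS,4S,8aR)-3-hydroxy-6,8a-dimethyl-3-(propan-2-yl)-1,2,3,3a,4,5,8,8a-octahydroazulen-4-yl 4-acetoxybenzoate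
Conditions: Et3N, DMAP, CH2Cl2, 0 °C to rt
Reagents that add atoms: none
Why: Acylation with an acid chloride under 4-dimethylaminopyridine catalysis takes place at the secondary hydroxyl only; the tertiary alcohol is too hindered to be esterified.

Step 15
Reactants: 20 (3R,3aS,4S,8aR)-3-hydroxy-6,8a-dimethyl-3-(propan-2-yl)-1,2,3,3a,4,5,8,8a-octahydroazulen-4-yl 4-acetoxybenzoate
Product: 21 ferutinine, (3R,3aS,4S,8aR)-3-hydroxy-6,8a-dimethyl-3-(propan-2-yl)-1,2,3,3a,4,5,8,8a-octahydroazulen-4-yl 4-hydroxybenzoate
Conditions: K2CO3 (cat.), MeOH, 0 °C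
Reagents that add atoms: none
Why: Methanolysis of the aryl acetate, which is far more electrophilic than the hindered secondary benzoate (phenoxide leaving group; the freed phenoxide further deactivates the benzoate); no stereocentre is involved.

## Compound list

1 | 3-methylcyclopent-2-en-1-one | CC1=CC(=O)CC1 | starting material
2 | 2-bromo-3-methylcyclopent-2-en-1-one | CC1=C(Br)C(=O)CC1 | intermediate
3 | 6-bromo-7-methyl-1,4-dioxaspiro[4.4]non-6-ene | CC1=C(Br)C2(CC1)OCCO2 | intermediate
4 | 6-ethenyl-7-methyl-1,4-dioxaspiro[4.4]non-6-ene | C=CC1=C(C)CCC12OCCO2 | intermediate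
5 | methyl acetoacetate | COC(=O)CC(C)=O | starting material
6 | methyl 2-diazo-3-oxobutanoate | COC(=O)C(=[N+]=[N-])C(C)=O | intermediate
7 | methyl 2-diazo-3-hydroxybutanoate (racemic) | COC(=O)C(=[N+]=[N-])C(C)O | intermediate
8 | methyl 2-diazobut-3-enoate | COC(=O)C(=[N+]=[N-])C=C | intermediate
9 | methyl (1S,2S)-1-ethenyl-2-(7-methyl-1,4-dioxaspiro[4.4]non-6-en-6-yl)cyclopropane-1-carboxylate | COC(=O)[C@]1(C=C)C[C@H]1C1=C(C)CCC12OCCO2 | intermediate
10 | methyl (8aR)-3,3-(ethylenedioxy)-8a-methyl-1,2,3,5,8,8a-hexahydroazulene-6-carboxylate | COC(=O)C1=CC[C@@]2(C)CCC3(OCCO3)C2=CC1 | intermediate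
11 | methyl (3aR,4S,8aR)-4-boranyl-3,3-(ethylenedioxy)-8a-methyl-1,2,3,3a,4,5,8,8a-octahydroazulene-6-carboxylate (monoalkylborane; B and H3a both α) | COC(=O)C1=CC[C@@]2(C)CCC3(OCCO3)[C@@H]2[C@@H](B)C1 | intermediate
12 | methyl (3aS,4S,8aR)-3,3-(ethylenedioxy)-4-hydroxy-8a-methyl-1,2,3,3a,4,5,8,8a-octahydroazulene-6-carboxylate | COC(=O)C1=CC[C@@]2(C)CCC3(OCCO3)[C@@H]2[C@@H](O)C1 | intermediate
13 | methyl (3aS,4S,8aR)-3,3-(ethylenedioxy)-8a-methyl-4-(triethylsilyloxy)-1,2,3,3a,4,5,8,8a-octahydroazulene-6-carboxylate | COC(=O)C1=CC[C@@]2(C)CCC3(OCCO3)[C@@H]2[C@@H](O[Si](CC)(CC)CC)C1 | intermediate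
14 | [(3aS,4S,8aR)-3,3-(ethylenedioxy)-8a-methyl-4-(triethylsilyloxy)-1,2,3,3a,4,5,8,8a-octahydroazulen-6-yl]methanol | OCC1=CC[C@@]2(C)CCC3(OCCO3)[C@@H]2[C@@H](O[Si](CC)(CC)CC)C1 | intermediate
15 | pyridinium [(3aS,4S,8aR)-3,3-(ethylenedioxy)-8a-methyl-4-(triethylsilyloxy)-1,2,3,3a,4,5,8,8a-octahydroazulen-6-yl]methyl sulfate | [O-]S(=O)(=O)OCC1=CC[C@@]2(C)CCC3(OCCO3)[C@@H]2[C@@H](O[Si](CC)(CC)CC)C1.c1cc[nH+]cc1 | intermediate
16 | (3aS,4S,8aR)-3,3-(ethylenedioxy)-6,8a-dimethyl-4-(triethylsilyloxy)-1,2,3,3a,4,5,8,8a-octahydroazulene | CC1=CC[C@@]2(C)CCC3(OCCO3)[C@@H]2[C@@H](O[Si](CC)(CC)CC)C1 | intermediate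
17 | (3aR,8S,8aS)-8-hydroxy-3a,6-dimethyl-3,3a,4,7,8,8a-hexahydroazulen-1(2H)-one | CC1=CC[C@@]2(C)CCC(=O)[C@@H]2[C@@H](O)C1 | intermediate
18 | jaeschkeanadiol, (3R,3aS,4S,8aR)-6,8a-dimethyl-3-(propan-2-yl)-1,2,3,3a,4,5,8,8a-octahydroazulene-3,4-diol | CC1=CC[C@@]2(C)CC[C@@](O)(C(C)C)[C@@H]2[C@@H](O)C1 | intermediate
19 | 4-acetoxybenzoyl chloride | CC(=O)Oc1ccc(cc1)C(Cl)=O | starting material
20 | (3R,3aS,4S,8aR)-3-hydroxy-6,8a-dimethyl-3-(propan-2-yl)-1,2,3,3a,4,5,8,8a-octahydroazulen-4-yl 4-acetoxybenzoate | CC1=CC[C@@]2(C)CC[C@@](O)(C(C)C)[C@@H]2[C@@H](OC(=O)c2ccc(OC(C)=O)cc2)C1 | intermediate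
21 | ferutinine | CC1=CC[C@@]2(C)CC[C@@](O)(C(C)C)[C@@H]2[C@@H](OC(=O)c2ccc(O)cc2)C1 | target

## Step count and least certain steps

Total step count: 15. Longest linear sequence: 12 steps (steps 1–3 and 7–15); steps 4–6 make the diazo ester for the convergent key step.

**Step 7 (key step).** The most likely failure is a slow Cope rearrangement of 9, because the C1 methyl group is the Z substituent in the boat transition state. At the temperature then required the C6–C8 cyclopropane bond can open reversibly (both termini are allylic), so the cis relationship and the enantiomeric integrity of 9 may erode before ring expansion. A second risk is carbenoid attack on the dioxolane (ylide formation or insertion next to oxygen) competing with addition to a hindered, twisted vinyl group. The fallback changes the ring-forming bond to C8=C9 and sets out from 1. Conjugate allylation (allyltrimethylsilane, TiCl4, CH2Cl2, −78 °C) with in situ aldol capture of the titanium enolate by 3-methylbut-3-enal would give (2S,3R)-2-[(1S)-1-hydroxy-3-methylbut-3-en-1-yl]-3-methyl-3-(prop-2-en-1-yl)cyclopentan-1-one F1, as the racemate and with the C5/C6 relationship set by the aldol step. Ring-closing metathesis with the second-generation Hoveyda–Grubbs catalyst then closes the cycloheptene. After separation of the enantiomers on a chiral stationary phase the route is rejoined at 17. This path is shorter but gives up the catalytic control of C1.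

**Step 8.** The most likely failure is poor or reversed facial selectivity. The cyclohepta-1,4-diene ring of 10 folds toward the α face, and C10 lies about as far out of the C5=C6 plane as the methyl group does, so attack syn to the methyl group may compete or dominate; borane may also reduce the enoate. The fallback exploits the opposite facial preference, setting out from 10 and returning at 12.
- Epoxidation (mCPBA, NaHCO3) on the β face would give the 3aβ,4β-epoxide of 10, F2.
- Lewis-acid-induced Meinwald rearrangement (BF3·OEt2, −78 °C) shifts H6 to the α face of C5, anti to the departing oxygen, giving the trans-fused ketone methyl (3aS,8aR)-3,3-(ethylenedioxy)-8a-methyl-4-oxo-1,2,3,3a,4,5,8,8a-octahydroazulene-6-carboxylate F3.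
- NaBH4 should attack anti to the syn-axial methyl group and give the 4β-alcohol methyl (3aS,4R,8aR)-3,3-(ethylenedioxy)-4-hydroxy-8a-methyl-1,2,3,3a,4,5,8,8a-octahydroazulene-6-carboxylate F4.
- Mitsunobu inversion with 4-nitrobenzoic acid (PPh3, DIAD) gives the 4α-ester methyl (3aS,4S,8aR)-3,3-(ethylenedioxy)-8a-methyl-4-[(4-nitrobenzoyl)oxy]-1,2,3,3a,4,5,8,8a-octahydroazulene-6-carboxylate F5.
- Methanolysis (K2CO3, MeOH) gives 12.

Whichever face of 10 is the more accessible, one of the two sequences should lead to 12.

**Step 13.** The most likely failure is enolisation of the ketone toward C5 (loss of the ring-fusion configuration, retro-aldol opening of the aldolate) or β-hydride reduction by the branched organometallic, in place of addition. The fallback sets out from 17 and installs the three carbons as an sp2 nucleophile without β-hydrogens. Prop-1-en-2-ylmagnesium bromide/CeCl3 would give (3S,3aS,4S,8aR)-6,8a-dimethyl-3-(prop-1-en-2-yl)-1,2,3,3a,4,5,8,8a-octahydroazulene-3,4-diol F6. Its 1,1-disubstituted alkene is then hydrogenated selectively in the presence of the trisubstituted ring alkene (H2, RhCl(PPh3)3, benzene), returning at 18.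

**Step 12.** The most likely failure is acid-promoted dehydration of the β-hydroxy ketone through the C5 enol, or epimerisation at C5, while the silyl ether is being cleaved. The fallback sets out from 16 and never exposes a free β-hydroxy ketone to acid. Neutral transketalisation (catalytic I2, acetone) would give (3aR,8S,8aS)-3a,6-dimethyl-8-(triethylsilyloxy)-3,3a,4,7,8,8a-hexahydroazulen-1(2H)-one F7. Organocerium addition as in step 13 gives (3R,3aS,4S,8aR)-6,8a-dimethyl-3-(propan-2-yl)-4-(triethylsilyloxy)-1,2,3,3a,4,5,8,8a-octahydroazulen-3-ol F8, and Bu4NF then frees the C6 hydroxyl, returning at 18.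

**Step 11.** The most likely failure is allylic transposition (hydride delivered to C9, giving the exocyclic methylene isomer) or incomplete sulfation of the hindered system. The fallback sets out from 14 and uses a π-allyl mechanism. Acetylation (Ac2O, pyridine) would give [(3aS,4S,8aR)-3,3-(ethylenedioxy)-8a-methyl-4-(triethylsilyloxy)-1,2,3,3a,4,5,8,8a-octahydroazulen-6-yl]methyl acetate F9. Reduction with LiEt3BH and zerovalent palladium, Pd(PPh3)4, delivers hydride to the primary terminus of the allyl complex, returning at 16.

## Further compounds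

F1 | step 7 | (2S,3R)-2-[(1S)-1-hydroxy-3-methylbut-3-en-1-yl]-3-methyl-3-(prop-2-en-1-yl)cyclopentan-1-one (made as the racemate) | C=CC[C@@]1(C)CCC(=O)[C@@H]1[C@@H](O)CC(C)=C
F2 | step 8 | 3aβ,4β-epoxide of 10 (oxygen cis to the angular methyl group) | COC(=O)C1=CC[C@@]2(C)CCC3(OCCO3)[C@]24O[C@@H]4C1
F3 | step 8 | methyl (3aS,8aR)-3,3-(ethylenedioxy)-8a-methyl-4-oxo-1,2,3,3a,4,5,8,8a-octahydroazulene-6-carboxylate | COC(=O)C1=CC[C@@]2(C)CCC3(OCCO3)[C@@H]2C(=O)C1
F4 | step 8 | methyl (3aS,4R,8aR)-3,3-(ethylenedioxy)-4-hydroxy-8a-methyl-1,2,3,3a,4,5,8,8a-octahydroazulene-6-carboxylate | COC(=O)C1=CC[C@@]2(C)CCC3(OCCO3)[C@@H]2[C@H](O)C1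
F5 | step 8 | methyl (3aS,4S,8aR)-3,3-(ethylenedioxy)-8a-methyl-4-[(4-nitrobenzoyl)oxy]-1,2,3,3a,4,5,8,8a-octahydroazulene-6-carboxylate | COC(=O)C1=CC[C@@]2(C)CCC3(OCCO3)[C@@H]2[C@@H](OC(=O)c2ccc(cc2)[N+](=O)[O-])C1
F6 | step 13 | (3S,3aS,4S,8aR)-6,8a-dimethyl-3-(prop-1-en-2-yl)-1,2,3,3a,4,5,8,8a-octahydroazulene-3,4-diol | CC1=CC[C@@]2(C)CC[C@@](O)(C(C)=C)[C@@H]2[C@@H](O)C1
F7 | step 12 | (3aR,8S,8aS)-3a,6-dimethyl-8-(triethylsilyloxy)-3,3a,4,7,8,8a-hexahydroazulen-1(2H)-one | CC1=CC[C@@]2(C)CCC(=O)[C@@H]2[C@@H](O[Si](CC)(CC)CC)C1
F8 | step 12 | (3R,3aS,4S,8aR)-6,8a-dimethyl-3-(propan-2-yl)-4-(triethylsilyloxy)-1,2,3,3a,4,5,8,8a-octahydroazulen-3-ol | CC1=CC[C@@]2(C)CC[C@@](O)(C(C)C)[C@@H]2[C@@H](O[Si](CC)(CC)CC)C1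
F9 | step 11 | [(3aS,4S,8aR)-3,3-(ethylenedioxy)-8a-methyl-4-(triethylsilyloxy)-1,2,3,3a,4,5,8,8a-octahydroazulen-6-yl]methyl acetate | CC(=O)OCC1=CC[C@@]2(C)CCC3(OCCO3)[C@@H]2[C@@H](O[Si](CC)(CC)CC)C1
A1 | alternative 1 | (1R,2S,3R)-2-[(1S)-1-hydroxy-3-methylbut-3-en-1-yl]-3-methyl-1-(propan-2-yl)-3-(prop-2-en-1-yl)cyclopentan-1-ol | C=CC[C@@]1(C)CC[C@@](O)(C(C)C)[C@@H]1[C@@H](O)CC(C)=C
A2 | alternative 2 | (1E,3R)-6-methyl-1-(trans-2-methylcyclopropyl)-3-(propan-2-yl)hepta-1,6-dien-3-ol (cyclopropane configuration not specified) | C=C(C)CC[C@@](O)(C(C)C)/C=C/C1CC1C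
A3 | alternative 2 | cis-fused 6,8a-dimethyl-3-(propan-2-yl)-1,2,3,3a,6,7,8,8a-octahydroazulen-3-ol (C6 configuration not specified) | CC1CC[C@]2(C)CC[C@@](O)(C(C)C)[C@@H]2C=C1
A4 | alternative 3 | trans-fused 3,4-dihydroxy-7a-methyl-3-(propan-2-yl)octahydroinden-6-one | O=C1C[C@@]2(C)CC[C@@](O)(C(C)C)[C@@H]2[C@@H](O)C1
A5 | alternative 3 | trans-fused 3,4-dihydroxy-8a-methyl-3-(propan-2-yl)decahydroazulen-6-one | O=C1CC[C@@]2(C)CC[C@@](O)(C(C)C)[C@@H]2[C@@H](O)C1
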